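**Retrosynthetic overview**
1. 26 ⇒ 23 (late angeloylation of C6–OH) ⇒ 21 (C4–OH-directed reduction of the C6 ketone, then C6–OH-directed epoxidation of C8=C9) ⇒ 16 (1,3-transposition of the C9=C10 alkene into the C10 acetate by epoxidation, selenolate opening and selenoxide elimination).
2. 16 ⇒ 12: the bonds C7–C8 and C5–C1 are cut together, by an intramolecular (4+3) cycloaddition of the oxyallyl cation C5–C6–C7 (from a dichloromethyl ketone) with the (E,E)-diene C1=C10–C9=C8. The five- and the seven-membered carbocycle form in this one operation; the oxirane is closed in the last step but one.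
3. Enabling feature: in the seven-membered ring the oxygen-bearing C6 lies between C5 and C7 (a ketone-level three-carbon unit), opposite the four-carbon unit C1–C10–C9–C8, whose 8,9-oxirane and C10 acetate are the oxidised form of a C9=C10 alkene. The cyclopentane carbons C2–C3–C4 join C1 to C5 and serve as the tether, and the C4–OH, β to C6, later steers the ketone reduction.
4. 12 ⇒ 7 + acetamide enolate + LiCHCl2 (C4 by chelation-controlled addition); 7 ⇒ dienal 3 + 3-methylbutan-2-one (C2 by boron aldol); 3 ⇒ crotonaldehyde.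

Key step: step 6

Remark (working numbering, used for all compounds): bicyclo[5.3.0]decane skeleton with the five-membered ring C1–C2–C3–C4–C5 and the seven-membered ring C1–C5–C6–C7–C8–C9–C10; C1 (CH3) and C5 (H) are the fusion atoms; β is the face of the C1 methyl group, α the opposite face.
Assumption: (+)-Ipc2BCl is taken to direct the enolate to the Si face of aldehyde 3; should the sense be opposite, (−)-Ipc2BCl is used. The C7 chloride of 14 is drawn β; its configuration is without consequence because it is removed in step 7.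

**Step 1**
Reactants: 1 (E)-but-2-enal; 2 2-(triphenyl-λ5-phosphanylidene)propanal
Product: 3 (2E,4E)-2-methylhexa-2,4-dienal
Conditions: PhMe, 90 °C (1 in excess)
Reagents that add atoms: none
Why: Wittig olefination with a stabilised formyl ylide is E-selective and should stop at the less electrophilic α-branched dienal; no stereocenter is formed.

**Step 2**
Reactants: 3 (2E,4E)-2-methylhexa-2,4-dienal; 4 3-methylbutan-2-one
Product: 7 (5S,6E,8E)-5-hydroxy-2,6-dimethyldeca-6,8-dien-3-one, via enol borinate 5 (not isolated), via boron aldolate 6 (not isolated)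
Conditions: 4, (+)-Ipc2BCl, Et3N, Et2O, −78 → 0 °C; then 3, −78 → −20 °C; H2O2, MeOH, pH 7 buffer
Reagents that add atoms: none
Why: Paterson-type boron aldol addition of a methyl ketone: enolisation on the methyl side and 1,2-addition to the Si face of the enal through a cyclic transition state biased by the isopinocampheyl ligands should set C2 as S, with the diene untouched.

**Step 3**
Reactants: 7 (5S,6E,8E)-5-hydroxy-2,6-dimethyldeca-6,8-dien-3-one; 8 N-methoxy-N-methylacetamide
Product: 10 (3S,5S,6E,8E)-3,5-dihydroxy-N-methoxy-N,6-dimethyl-3-(propan-2-yl)deca-6,8-dienamide, via lithium enolate 9 (not isolated)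
Conditions: 8, LiN(iPr)2, THF, −78 °C; then 7 precomplexed with MgBr2·OEt2, −78 → −40 °C; aq. NH4Cl
Reagents that add atoms: none
Why: Chelation-controlled (1,3-chelate) aldol-type addition of an amide enolate to a β-hydroxy ketone: magnesium bridges the C2 alkoxide and the C4 carbonyl in a half-chair with the dienyl group pseudo-equatorial, and axial attack of the external enolate should place the new C4–OH syn to the C2–OH along the isopropyl chain (4S).

**Step 4**
Reactants: 10 (3S,5S,6E,8E)-3,5-dihydroxy-N-methoxy-N,6-dimethyl-3-(propan-2-yl)deca-6,8-dienamide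
Product: 11 (3S,5S,6E,8E)-N-methoxy-N,6-dimethyl-3-(propan-2-yl)-3,5-bis(triethylsilyloxy)deca-6,8-dienamide
Conditions: Et3SiOTf, 2,6-lutidine, CH2Cl2, −78 → 0 °C
Reagents that add atoms: triethylsilyl trifluoromethanesulfonate, CC[Si](CC)(CC)OS(=O)(=O)C(F)(F)F
Why: Silyl triflate/2,6-lutidine silylation is forceful enough for the tertiary C4–OH as well as the secondary C2–OH and blocks retro-aldol and hemiketal chemistry in steps 5 and 6; no stereocenter is touched.

**Step 5**
Reactants: 11 (3S,5S,6E,8E)-N-methoxy-N,6-dimethyl-3-(propan-2-yl)-3,5-bis(triethylsilyloxy)deca-6,8-dienamide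
Product: 12 (4S,6S,7E,9E)-1,1-dichloro-7-methyl-4-(propan-2-yl)-4,6-bis(triethylsilyloxy)undeca-7,9-dien-2-one
Conditions: CH2Cl2, LiN(iPr)2, THF, −78 °C; then 11; AcOH quench at −78 °C
Reagents that add atoms: dichloromethyllithium (from CH2Cl2 and LiN(iPr)2), [Li]C(Cl)Cl
Why: Weinreb ketone synthesis with a lithium carbenoid: the chelated tetrahedral adduct should survive until the acidic quench, so the α,α-dichloromethyl ketone forms without over-addition or epimerisation.

**Step 6**
Reactants: 12 (4S,6S,7E,9E)-1,1-dichloro-7-methyl-4-(propan-2-yl)-4,6-bis(triethylsilyloxy)undeca-7,9-dien-2-one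
Product: 14 7β-chloro-1β,8α-dimethyl-4α-(propan-2-yl)-2α,4β-bis(triethylsilyloxy)-5α-H-bicyclo[5.3.0]dec-9-en-6-one, via oxyallyl zwitterion 13 (not isolated)
Conditions: Et3N, CF3CH2OH (high dilution), 0 °C → rt
Reagents that add atoms: none
Why: Et3N enolises 12 towards C5 and chloride leaves C7 in the ionising, weakly nucleophilic CF3CH2OH, so that the chlorine-stabilised oxyallyl zwitterion 13 (2π, C5–C6–C7) adds across C1 and C8 of the tethered diene (4π) in a concerted but asynchronous (4+3) cycloaddition; the closest known reaction type is the Föhlisch (amine/fluorinated alcohol) (4+3) cycloaddition of α-halo ketones with 1,3-dienes in its intramolecular, three-atom-tethered form, which gives hydroazulenones. The cyclopentane closes through the C5–C1 bond (5-exo attack of the cation terminus on the C1=C10 bond, tether C2–C3–C4) and the cycloheptenone through the C7–C8 bond (second bond of the cycloaddition, 7-endo collapse of the C7 enolate on the allyl cation in the stepwise limit). C8 is set by suprafacial addition to the (E,E)-diene, which puts C8–H on the face of the inside C1 methyl (C8–CH3 α). C1 and C5 are set by the extended (exo) transition state that gives the trans fusion: the C2 silyloxy group then lies in the plane of C1=C10 beside C10–H (minimal 1,3-allylic strain), whereas the compact arrangement would press it against the C1 methyl, and the C4 isopropyl group turns away from C6–O of the W-shaped cation so that the diene adds to the face that leaves C6 cis to the C4 oxygen. The step needs periselectivity ((4+3) over five-membered (3+2) closure, solvent capture and Favorskii rearrangement) and trans over cis fusion; these should be secured by the chlorine substituent (longer-lived cation), the short tether and high dilution, the single inside substituent of the (E,E)-diene and the two silyloxy stereocentres.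

**Step 7**
Reactants: 14 7β-chloro-1β,8α-dimethyl-4α-(propan-2-yl)-2α,4β-bis(triethylsilyloxy)-5α-H-bicyclo[5.3.0]dec-9-en-6-one
Product: 16 2α,4β-dihydroxy-1β,8α-dimethyl-4α-(propan-2-yl)-5α-H-bicyclo[5.3.0]dec-9-en-6-one, via dechlorinated bis-silyl ether 15 (not isolated)
Conditions: Zn dust, NH4Cl, MeOH, rt; then HF·pyridine, pyridine, THF, 0 °C → rt
Reagents that add atoms: none
Why: Reductive dehalogenation of the α-chloro ketone through its zinc enolate makes C7 a CH2 group, and fluoride then cleaves both Si–O bonds; under these near-neutral conditions C5 should not epimerise.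

**Step 8**
Reactants: 16 2α,4β-dihydroxy-1β,8α-dimethyl-4α-(propan-2-yl)-5α-H-bicyclo[5.3.0]dec-9-en-6-one
Product: 17 9α,10α-epoxy-2α,4β-dihydroxy-1β,8α-dimethyl-4α-(propan-2-yl)-5α-H-bicyclo[5.3.0]decan-6-one
Conditions: VO(acac)2 (cat.), tBuOOH, CH2Cl2, 0 °C → rt
Reagents that add atoms: tert-butyl hydroperoxide, CC(C)(C)OO
Why: Vanadium-catalysed hydroxyl-directed epoxidation: the homoallylic C2–OH on the α face binds vanadium and should deliver oxygen to the α face of C9=C10, which is also the face opposite the axial C1 methyl, setting C9 and C10.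

**Step 9**
Reactants: 17 9α,10α-epoxy-2α,4β-dihydroxy-1β,8α-dimethyl-4α-(propan-2-yl)-5α-H-bicyclo[5.3.0]decan-6-one
Product: 18 2α,4β,10α-trihydroxy-1β,8α-dimethyl-9β-(phenylselanyl)-4α-(propan-2-yl)-5α-H-bicyclo[5.3.0]decan-6-one
Conditions: PhSeSePh, NaBH4 (no excess), EtOH, 0 °C → rt (until H2 evolution ends); then 17, rt → 50 °C
Reagents that add atoms: diphenyl diselenide, c1ccc(cc1)[Se][Se]c1ccccc1
Why: Sharpless–Lauer epoxide opening: the selenolate should attack C9 from the β face with inversion rather than the neopentyl C10 (shielded by the C1 methyl), giving the trans β-hydroxy selenide with C10–OH α.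

**Step 10**
Reactants: 18 2α,4β,10α-trihydroxy-1β,8α-dimethyl-9β-(phenylselanyl)-4α-(propan-2-yl)-5α-H-bicyclo[5.3.0]decan-6-one
Product: 19 2α,10α-diacetoxy-4β-hydroxy-1β,8α-dimethyl-9β-(phenylselanyl)-4α-(propan-2-yl)-5α-H-bicyclo[5.3.0]decan-6-one
Conditions: Ac2O, DMAP (cat.), pyridine, rt
Reagents that add atoms: acetic anhydride, CC(=O)OC(C)=O
Why: DMAP-catalysed acetylation should esterify the two secondary alcohols and leave the tertiary C4–OH, flanked by the isopropyl group and the ring fusion, free; no stereocenter changes.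

**Step 11**
Reactants: 19 2α,10α-diacetoxy-4β-hydroxy-1β,8α-dimethyl-9β-(phenylselanyl)-4α-(propan-2-yl)-5α-H-bicyclo[5.3.0]decan-6-one
Product: 21 2α,10α-diacetoxy-4β-hydroxy-1β,8-dimethyl-4α-(propan-2-yl)-5α-H-bicyclo[5.3.0]dec-8-en-6-one, via selenoxide 20 (not isolated)
Conditions: mCPBA, CH2Cl2, −78 °C; then iPr2NH, −78 °C → rt
Reagents that add atoms: none
Why: Selenide oxidation and selenoxide syn-elimination: the β selenoxide at C9 should eliminate with the syn β hydrogen at C8, away from the oxygen-bearing C10, giving the C8=C9 allylic acetate with C10 unchanged.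

**Step 12**
Reactants: 21 2α,10α-diacetoxy-4β-hydroxy-1β,8-dimethyl-4α-(propan-2-yl)-5α-H-bicyclo[5.3.0]dec-8-en-6-one
Product: 22 2α,10α-diacetoxy-1β,8-dimethyl-4α-(propan-2-yl)-5α-H-bicyclo[5.3.0]dec-8-ene-4β,6α-diol
Conditions: Me4NBH(OAc)3, MeCN/AcOH, −30 → −20 °C
Reagents that add atoms: none
Why: Evans–Saksena directed reduction: the C4–OH exchanges onto boron and should deliver hydride through a six-membered transition state to the face of the C6 carbonyl that it overhangs, giving the 1,3-anti diol with C6–OH α.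

**Step 13**
Reactants: 22 2α,10α-diacetoxy-1β,8-dimethyl-4α-(propan-2-yl)-5α-H-bicyclo[5.3.0]dec-8-ene-4β,6α-diol
Product: 23 2α,10α-diacetoxy-8α,9α-epoxy-1β,8β-dimethyl-4α-(propan-2-yl)-5α-H-bicyclo[5.3.0]decane-4β,6α-diol
Conditions: VO(acac)2 (cat.), tBuOOH, CH2Cl2, 0 °C → rt
Reagents that add atoms: tert-butyl hydroperoxide, CC(C)(C)OO
Why: Vanadium-catalysed directed epoxidation: the homoallylic α C6–OH should deliver oxygen to the α face of the trisubstituted C8=C9 bond (β face shielded by the C1 methyl), setting C8 and C9 with the oxirane cis to the C10 acetate.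

**Step 14**
Reactants: 23 2α,10α-diacetoxy-8α,9α-epoxy-1β,8β-dimethyl-4α-(propan-2-yl)-5α-H-bicyclo[5.3.0]decane-4β,6α-diol; 24 (Z)-2-methylbut-2-enoic acid (angelic acid)
Product: 26 2α,10α-diacetoxy-6α-[(Z)-2-methylbut-2-enoyloxy]-8α,9α-epoxy-4β-hydroxy-1β,8β-dimethyl-4α-(propan-2-yl)-5α-H-bicyclo[5.3.0]decane (CNP0170993.1), via mixed anhydride 25 (not isolated)
Conditions: 24, 2,4,6-trichlorobenzoyl chloride, Et3N, PhMe, rt; then 23, 80 °C
Reagents that add atoms: none
Why: Yamaguchi-type esterification through mixed anhydride 25 should acylate the only secondary alcohol; omitting DMAP keeps the (Z) geometry of the angelate, and the tertiary C4–OH does not react.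

**Compound list**
1 | (E)-but-2-enal | C/C=C/C=O | starting material
2 | 2-(triphenyl-λ5-phosphanylidene)propanal | CC(C=O)=P(c1ccccc1)(c1ccccc1)c1ccccc1 | starting material
3 | (2E,4E)-2-methylhexa-2,4-dienal | C/C=C/C=C(\C)C=O | intermediate
4 | 3-methylbutan-2-one | CC(C)C(C)=O | starting material
5 | enol diisopinocampheylborinate of 4 | C=C(OB([C@H]1C[C@H]2C[C@@H]([C@@H]1C)C2(C)C)[C@H]1C[C@H]2C[C@@H]([C@@H]1C)C2(C)C)C(C)C | intermediate
6 | diisopinocampheylboron aldolate of 7 | CC(C)C(=O)C[C@H](OB([C@H]1C[C@H]2C[C@@H]([C@@H]1C)C2(C)C)[C@H]1C[C@H]2C[C@@H]([C@@H]1C)C2(C)C)/C(C)=C/C=C/C | intermediate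
7 | (5S,6E,8E)-5-hydroxy-2,6-dimethyldeca-6,8-dien-3-one | CC(C)C(=O)C[C@H](O)/C(C)=C/C=C/C | intermediate
8 | N-methoxy-N-methylacetamide | CC(=O)N(C)OC | starting material
9 | lithium enolate of 8 | [Li+].C=C([O-])N(C)OC | intermediate
10 | (3S,5S,6E,8E)-3,5-dihydroxy-N-methoxy-N,6-dimethyl-3-(propan-2-yl)deca-6,8-dienamide | CON(C)C(=O)C[C@](O)(C(C)C)C[C@H](O)/C(C)=C/C=C/C | intermediate
11 | (3S,5S,6E,8E)-N-methoxy-N,6-dimethyl-3-(propan-2-yl)-3,5-bis(triethylsilyloxy)deca-6,8-dienamide | CON(C)C(=O)C[C@](O[Si](CC)(CC)CC)(C(C)C)C[C@H](O[Si](CC)(CC)CC)/C(C)=C/C=C/C | intermediate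
12 | (4S,6S,7E,9E)-1,1-dichloro-7-methyl-4-(propan-2-yl)-4,6-bis(triethylsilyloxy)undeca-7,9-dien-2-one | ClC(Cl)C(=O)C[C@](O[Si](CC)(CC)CC)(C(C)C)C[C@H](O[Si](CC)(CC)CC)/C(C)=C/C=C/C | intermediate
13 | chloro-oxyallyl zwitterion from 12 (2-oxidoallyl cation C5–C6–C7) | Cl[CH+]/C([O-])=C/[C@](O[Si](CC)(CC)CC)(C(C)C)C[C@H](O[Si](CC)(CC)CC)/C(C)=C/C=C/C | intermediate
14 | 7β-chloro-1β,8α-dimethyl-4α-(propan-2-yl)-2α,4β-bis(triethylsilyloxy)-5α-H-bicyclo[5.3.0]dec-9-en-6-one | O=C1[C@H](Cl)[C@@H](C)C=C[C@@]2(C)[C@@H](O[Si](CC)(CC)CC)C[C@@](O[Si](CC)(CC)CC)(C(C)C)[C@H]12 | intermediate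
15 | 1β,8α-dimethyl-4α-(propan-2-yl)-2α,4β-bis(triethylsilyloxy)-5α-H-bicyclo[5.3.0]dec-9-en-6-one | O=C1C[C@@H](C)C=C[C@@]2(C)[C@@H](O[Si](CC)(CC)CC)C[C@@](O[Si](CC)(CC)CC)(C(C)C)[C@H]12 | intermediate
16 | 2α,4β-dihydroxy-1β,8α-dimethyl-4α-(propan-2-yl)-5α-H-bicyclo[5.3.0]dec-9-en-6-one | O=C1C[C@@H](C)C=C[C@@]2(C)[C@@H](O)C[C@@](O)(C(C)C)[C@H]12 | intermediate
17 | 9α,10α-epoxy-2α,4β-dihydroxy-1β,8α-dimethyl-4α-(propan-2-yl)-5α-H-bicyclo[5.3.0]decan-6-one | O=C1C[C@@H](C)[C@H]2O[C@H]2[C@@]2(C)[C@@H](O)C[C@@](O)(C(C)C)[C@H]12 | intermediate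
18 | 2α,4β,10α-trihydroxy-1β,8α-dimethyl-9β-(phenylselanyl)-4α-(propan-2-yl)-5α-H-bicyclo[5.3.0]decan-6-one | O=C1C[C@@H](C)[C@H]([Se]c3ccccc3)[C@@H](O)[C@@]2(C)[C@@H](O)C[C@@](O)(C(C)C)[C@H]12 | intermediate
19 | 2α,10α-diacetoxy-4β-hydroxy-1β,8α-dimethyl-9β-(phenylselanyl)-4α-(propan-2-yl)-5α-H-bicyclo[5.3.0]decan-6-one | O=C1C[C@@H](C)[C@H]([Se]c3ccccc3)[C@@H](OC(C)=O)[C@@]2(C)[C@@H](OC(C)=O)C[C@@](O)(C(C)C)[C@H]12 | intermediate
20 | Se-oxide of 19 (9β-phenylseleninyl compound) | O=C1C[C@@H](C)[C@H]([Se](=O)c3ccccc3)[C@@H](OC(C)=O)[C@@]2(C)[C@@H](OC(C)=O)C[C@@](O)(C(C)C)[C@H]12 | intermediate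
21 | 2α,10α-diacetoxy-4β-hydroxy-1β,8-dimethyl-4α-(propan-2-yl)-5α-H-bicyclo[5.3.0]dec-8-en-6-one | O=C1CC(C)=C[C@@H](OC(C)=O)[C@@]2(C)[C@@H](OC(C)=O)C[C@@](O)(C(C)C)[C@H]12 | intermediate
22 | 2α,10α-diacetoxy-1β,8-dimethyl-4α-(propan-2-yl)-5α-H-bicyclo[5.3.0]dec-8-ene-4β,6α-diol | O[C@H]1CC(C)=C[C@@H](OC(C)=O)[C@@]2(C)[C@@H](OC(C)=O)C[C@@](O)(C(C)C)[C@H]12 | intermediate
23 | 2α,10α-diacetoxy-8α,9α-epoxy-1β,8β-dimethyl-4α-(propan-2-yl)-5α-H-bicyclo[5.3.0]decane-4β,6α-diol | O[C@H]1C[C@@]2(C)O[C@H]2[C@@H](OC(C)=O)[C@@]2(C)[C@@H](OC(C)=O)C[C@@](O)(C(C)C)[C@H]12 | intermediate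
24 | (Z)-2-methylbut-2-enoic acid (angelic acid) | C/C=C(/C)C(=O)O | starting material
25 | angelic 2,4,6-trichlorobenzoic mixed anhydride | C/C=C(/C)C(=O)OC(=O)c1c(Cl)cc(Cl)cc1Cl | intermediate
26 | 2α,10α-diacetoxy-6α-[(Z)-2-methylbut-2-enoyloxy]-8α,9α-epoxy-4β-hydroxy-1β,8β-dimethyl-4α-(propan-2-yl)-5α-H-bicyclo[5.3.0]decane (CNP0170993.1) | C/C=C(/C)C(=O)O[C@H]1C[C@@]2(C)O[C@H]2[C@@H](OC(C)=O)[C@@]2(C)[C@@H](OC(C)=O)C[C@@](O)(C(C)C)[C@H]12 | target

**Totals**
Total step count: 14. Longest linear sequence: 14 steps (1 → 26); the route is fully linear.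

**Steps most likely to fail**

1. Step 6 (key cycloaddition). The oxyallyl zwitterion may be lost before the diene reaches the s-cis geometry (the C1 methyl is an inside substituent). Loss would occur by 1,2-shift or β-elimination at the C4 silyloxy carbon, by Favorskii-type solvent capture, or by five-membered (3+2) closure; the cis ring fusion may also compete.
   Fallback (sets out from 7, comes back at 16): the cycloaddition is run intermolecularly with an oxyallyl cation that carries no β-oxygen, and the cyclopentane is closed afterwards by an aldol addition under thermodynamic control. Silylation of 7 (Et3SiOTf, 2,6-lutidine) gives (5S,6E,8E)-2,6-dimethyl-5-(triethylsilyloxy)deca-6,8-dien-3-one F1. Its (4+3) cycloaddition with the symmetrical dichloro-oxyallyl cation from 1,1,3-trichloropropan-2-one (Et3N, CF3CH2OH) forms the same two bonds and should give the 5,7-dichloro-1β,8α-dimethylcyclohept-9-en-6-one F2, with facial control at C1 resting only on the neighbouring C2 silyloxy centre. Zn dust/NH4Cl should remove both chlorines to give cycloheptenone F3. KOtBu in tBuOH/THF at 0 °C should add C5 to the isopropyl ketone and close the cyclopentane to the trans-fused hydroxy ketone F4. HF·pyridine then gives 16. The inside methyl is intrinsic to any (4+3) union at these two bonds, so this fallback removes the decay channels at C4 and the tether strain, not that constraint.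

2. Step 3 (C4 carbinol). Facial selectivity may be poor if magnesium chelation is weak in THF, and the ketone may be enolised or the alkoxide may undergo retro-aldol cleavage.
   Fallback (sets out from 3, comes back at 10; it also replaces step 2): both centres are set on a six-membered ring. Hetero-Diels–Alder reaction of 3 with (E)-1-methoxy-3-(trimethylsilyloxy)buta-1,3-diene (Ti(OiPr)4 and the BINOL enantiomer that leads to the 6S product, 4 Å sieves) should give (6S)-6-[(2E,4E)-hexa-2,4-dien-2-yl]-2-methoxy-4-(trimethylsilyloxy)-5,6-dihydro-2H-pyran F5. CF3CO2H converts it into (2S)-2-[(2E,4E)-hexa-2,4-dien-2-yl]-2,3-dihydro-4H-pyran-4-one F6. iPrMgCl/CeCl3 should add 1,2 along the axial trajectory and give (2S,4R)-2-[(2E,4E)-hexa-2,4-dien-2-yl]-4-(propan-2-yl)-3,4-dihydro-2H-pyran-4-ol F7, with the hydroxyl cis to the dienyl group. Hg(OAc)2-catalysed hydration of the enol ether (THF/H2O) gives (4S,6S)-6-[(2E,4E)-hexa-2,4-dien-2-yl]-4-(propan-2-yl)oxane-2,4-diol F8. Oxidation (TEMPO, PhI(OAc)2) gives (4S,6S)-6-[(2E,4E)-hexa-2,4-dien-2-yl]-4-hydroxy-4-(propan-2-yl)oxan-2-one F9. Me3Al/MeNHOMe·HCl opens the lactone to 10.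

3. Step 14 (angeloylation). Acylation of the hindered C6–OH is slow, and the angelate may isomerise to the tiglate by reversible conjugate addition during the reaction.
   Fallback (sets out from 23, comes back at 26): the Z double bond is built on the ester. Esterification of 23 with 2-[bis(2,2,2-trifluoroethoxy)phosphoryl]propanoic acid (DCC, DMAP) gives the C6 2-[bis(2,2,2-trifluoroethoxy)phosphoryl]propanoate of 23 F10. Still–Gennari olefination with acetaldehyde (KN(SiMe3)2, 18-crown-6, THF, −78 °C) should then give 26 with Z selectivity.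

**Further compounds**
F1 | step 6 | (5S,6E,8E)-2,6-dimethyl-5-(triethylsilyloxy)deca-6,8-dien-3-one | CC(C)C(=O)C[C@H](O[Si](CC)(CC)CC)/C(C)=C/C=C/C
F2 | step 6 | 5,7-dichloro-1β,8α-dimethyl-1α-[(1S)-4-methyl-3-oxo-1-(triethylsilyloxy)pentyl]cyclohept-9-en-6-one (working numbering; chloro epimers) | O=C1C(Cl)[C@@H](C)C=C[C@@](C)([C@@H](O[Si](CC)(CC)CC)CC(=O)C(C)C)C1Cl
F3 | step 6 | 1β,8α-dimethyl-1α-[(1S)-4-methyl-3-oxo-1-(triethylsilyloxy)pentyl]cyclohept-9-en-6-one (working numbering) | O=C1C[C@@H](C)C=C[C@@](C)([C@@H](O[Si](CC)(CC)CC)CC(=O)C(C)C)C1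
F4 | step 6 | 4β-hydroxy-1β,8α-dimethyl-4α-(propan-2-yl)-2α-(triethylsilyloxy)-5α-H-bicyclo[5.3.0]dec-9-en-6-one | O=C1C[C@@H](C)C=C[C@@]2(C)[C@@H](O[Si](CC)(CC)CC)C[C@@](O)(C(C)C)[C@H]12
F5 | step 3 | (6S)-6-[(2E,4E)-hexa-2,4-dien-2-yl]-2-methoxy-4-(trimethylsilyloxy)-5,6-dihydro-2H-pyran (anomer mixture) | COC1C=C(O[Si](C)(C)C)C[C@H](O1)/C(C)=C/C=C/C
F6 | step 3 | (2S)-2-[(2E,4E)-hexa-2,4-dien-2-yl]-2,3-dihydro-4H-pyran-4-one | O=C1C[C@H](OC=C1)/C(C)=C/C=C/C
F7 | step 3 | (2S,4R)-2-[(2E,4E)-hexa-2,4-dien-2-yl]-4-(propan-2-yl)-3,4-dihydro-2H-pyran-4-ol | CC(C)[C@]1(O)C[C@H](OC=C1)/C(C)=C/C=C/C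
F8 | step 3 | (4S,6S)-6-[(2E,4E)-hexa-2,4-dien-2-yl]-4-(propan-2-yl)oxane-2,4-diol (anomer mixture) | CC(C)[C@]1(O)C[C@H](OC(O)C1)/C(C)=C/C=C/C
F9 | step 3 | (4S,6S)-6-[(2E,4E)-hexa-2,4-dien-2-yl]-4-hydroxy-4-(propan-2-yl)oxan-2-one | CC(C)[C@]1(O)C[C@H](OC(=O)C1)/C(C)=C/C=C/C
F10 | step 14 | C6 2-[bis(2,2,2-trifluoroethoxy)phosphoryl]propanoate of 23 | CC(C(=O)O[C@H]1C[C@@]2(C)O[C@H]2[C@@H](OC(C)=O)[C@@]2(C)[C@@H](OC(C)=O)C[C@@](O)(C(C)C)[C@H]12)P(=O)(OCC(F)(F)F)OCC(F)(F)F
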